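The pyran ring C is disconnected at the O1–C8a aryl ether bond. Ring A has hydrogen on C8, flanked by the C7 oxygen and by C8a, the carbon that bears O1. A bromine placed on C8 therefore lets a base remove C8a–H and expel bromide, giving the C8≡C8a aryne, which the tethered primary alkoxide captures at C8a. One operation thus forms O1–C8a, closes ring C and removes the halogen, leaving the preset C3 stereocentre alone. The precursor is an open-chain (2R)-2,3-diarylpropan-1-ol: ring B is the MOM-protected chromene, ring A a 5-bromo-2-methoxy-4-(methoxymethoxy)phenyl group, assembled by auxiliary-controlled benzylation of an arylacetyl imide and hydride cleavage.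

Key step: step 13

Assumption: isoflavan numbering (O1, C2, C3, C4, C4a, C5 to C8, C8a; ring A the benzo ring, ring C the pyran, ring B the aryl group on C3) is used for the target and, by analogy, for its open-chain precursors; LiTMP, TosMIC and oxazolidinone 19 are taken as purchased reagents.

Step 1
Reactants: 1 4-hydroxy-2-methoxybenzaldehyde
Product: 2 5-bromo-4-hydroxy-2-methoxybenzaldehyde
Conditions: NBS (1.0 equiv), MeCN, 0 °C → rt
Reagents that add atoms: N-bromosuccinimide, O=C1CCC(=O)N1Br
Why: Electrophilic aromatic bromination of an activated phenol should go to C5, which is ortho to the free hydroxyl and para to the methoxy group, because the only other activated site, C3, is shielded between the two oxygens; C5 becomes C8 of the isoflavan.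

Step 2
Reactants: 2 5-bromo-4-hydroxy-2-methoxybenzaldehyde
Product: 3 5-bromo-2-methoxy-4-(methoxymethoxy)benzaldehyde
Conditions: MOMCl, i-Pr2NEt, CH2Cl2, 0 °C → rt
Reagents that add atoms: chloromethyl methyl ether, COCCl
Why: Williamson-type O-alkylation of the acidic phenol with the reactive chloromethyl ether gives a MOM acetal that is stable to every basic step that follows and is cleaved only by acid.

Step 3
Reactants: 3 5-bromo-2-methoxy-4-(methoxymethoxy)benzaldehyde
Product: 4 [5-bromo-2-methoxy-4-(methoxymethoxy)phenyl]methanol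
Conditions: NaBH4, MeOH/THF, 0 °C
Reagents that add atoms: none
Why: Borohydride reduction of an aryl aldehyde is fast at 0 °C and leaves the aryl bromide and the MOM acetal untouched.

Step 4
Reactants: 4 [5-bromo-2-methoxy-4-(methoxymethoxy)phenyl]methanol
Product: 5 1-bromo-5-(bromomethyl)-4-methoxy-2-(methoxymethoxy)benzene
Conditions: PPh3, CBr4, CH2Cl2, 0 °C; used at once
Reagents that add atoms: carbon tetrabromide, BrC(Br)(Br)Br
Why: Appel bromination converts the benzylic alcohol to the bromide under essentially neutral conditions that spare the MOM acetal, and the ring bromine tempers the tendency of this electron-rich benzylic bromide to ionise.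

Step 5
Reactants: 6 2,4-dihydroxybenzaldehyde
Product: 7 2-hydroxy-4-(methoxymethoxy)benzaldehyde
Conditions: MOMCl (1.05 equiv), K2CO3, acetone, 0 °C → rt
Reagents that add atoms: chloromethyl methyl ether, COCCl
Why: Chemoselective Williamson-type etherification should occur only at the 4-hydroxyl, because the 2-hydroxyl is held in a hydrogen bond to the formyl oxygen and is the weaker nucleophile.

Step 6
Reactants: 7 2-hydroxy-4-(methoxymethoxy)benzaldehyde; 8 3-chloro-3-methylbut-1-yne
Product: 9 4-(methoxymethoxy)-2-[(2-methylbut-3-yn-2-yl)oxy]benzaldehyde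
Conditions: DBU, CuCl2·2H2O (cat.), MeCN, 0 °C → rt
Reagents that add atoms: none
Why: Copper-catalysed propargylic etherification of a phenol with a tertiary propargylic chloride (Godfrey-type conditions) passes through a copper-bound propargyl cation equivalent that the phenoxide traps at oxygen, which bypasses an SN2 reaction at a tertiary carbon and should overcome the low reactivity of the hydrogen-bonded phenol.

Step 7
Reactants: 9 4-(methoxymethoxy)-2-[(2-methylbut-3-yn-2-yl)oxy]benzaldehyde
Product: 12 5-(methoxymethoxy)-2,2-dimethyl-2H-chromene-8-carbaldehyde, via allenyl phenol 10 (not isolated), via ortho-quinone methide 11 (not isolated)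
Conditions: N,N-diethylaniline, 170 °C
Reagents that add atoms: none
Why: Thermal aromatic propargyl Claisen rearrangement can end productively only on C3 because the other ortho carbon carries the formyl group, and the following 1,5-hydrogen shift and oxa-6π electrocyclisation deliver the 2,2-dimethyl-2H-chromene fused through the former 2-oxygen, which places the formyl group on C8 and the MOM ether on C5 of the chromene.

Step 8
Reactants: 12 5-(methoxymethoxy)-2,2-dimethyl-2H-chromene-8-carbaldehyde
Product: 15 2-[5-(methoxymethoxy)-2,2-dimethyl-2H-chromen-8-yl]acetonitrile, via tosyl oxazoline 13 (not isolated), via N-formyl enamide 14 (not isolated)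
Conditions: TosMIC (1.1 equiv), KOt-Bu (2.2 equiv), DME, −40 °C; then MeOH, reflux
Reagents that add atoms: tosylmethyl isocyanide, Cc1ccc(cc1)S(=O)(=O)C[N+]#[C-]
Why: Van Leusen reductive cyanation, in which the TosMIC anion adds to the aldehyde and cyclises, base opens the oxazoline at low temperature before it can aromatise, and methanolysis of the formyl group followed by loss of sulfinate leaves the nitrile with one carbon more than the aldehyde.

Step 9
Reactants: 15 2-[5-(methoxymethoxy)-2,2-dimethyl-2H-chromen-8-yl]acetonitrile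
Product: 18 2-[5-(methoxymethoxy)-2,2-dimethyl-2H-chromen-8-yl]acetic acid, via primary amide 16 (not isolated), via potassium carboxylate 17 (not isolated)
Conditions: KOH, EtOH/H2O, reflux; then 1 M HCl to pH 4, 0 °C
Reagents that add atoms: potassium hydroxide, [K+].[OH-]; water, O
Why: Alkaline nitrile hydrolysis is tolerated by the MOM acetal and the chromene, and the acid is released by brief cold acidification to pH 4 so that the acetal never meets strong acid.

Step 10
Reactants: 18 2-[5-(methoxymethoxy)-2,2-dimethyl-2H-chromen-8-yl]acetic acid; 19 (4R)-4-benzyl-1,3-oxazolidin-2-one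
Product: 21 (4R)-4-benzyl-3-{2-[5-(methoxymethoxy)-2,2-dimethyl-2H-chromen-8-yl]acetyl}-1,3-oxazolidin-2-one, via mixed pivalic anhydride 20 (not isolated)
Conditions: PivCl, Et3N, THF, −20 °C; then 19, LiCl, −20 °C → rt
Reagents that add atoms: none
Why: N-Acylation of the oxazolidinone by a mixed anhydride under LiCl/Et3N activation is directed to the arylacetyl carbonyl because the pivaloyl carbonyl is hindered.

Step 11
Reactants: 21 (4R)-4-benzyl-3-{2-[5-(methoxymethoxy)-2,2-dimethyl-2H-chromen-8-yl]acetyl}-1,3-oxazolidin-2-one; 5 1-bromo-5-(bromomethyl)-4-methoxy-2-(methoxymethoxy)benzene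
Product: 23 (4R)-4-benzyl-3-{(2R)-3-[5-bromo-2-methoxy-4-(methoxymethoxy)phenyl]-2-[5-(methoxymethoxy)-2,2-dimethyl-2H-chromen-8-yl]propanoyl}-1,3-oxazolidin-2-one, via sodium (Z)-enolate 22 (not isolated)
Conditions: NaN(SiMe3)2 (1.1 equiv), THF, −78 °C; then 5, −78 → −40 °C; AcOH quench
Reagents that add atoms: none
Why: Evans asymmetric alkylation, in which the chelated (Z)-enolate is shielded on one face by the C4 benzyl group of the (R)-auxiliary so that the benzylic bromide enters from the open face and sets the new centre as R (the future C3), while low temperature and an acidic quench protect the acidic α-aryl position from epimerisation.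

Step 12
Reactants: 23 (4R)-4-benzyl-3-{(2R)-3-[5-bromo-2-methoxy-4-(methoxymethoxy)phenyl]-2-[5-(methoxymethoxy)-2,2-dimethyl-2H-chromen-8-yl]propanoyl}-1,3-oxazolidin-2-one
Product: 24 (2R)-3-[5-bromo-2-methoxy-4-(methoxymethoxy)phenyl]-2-[5-(methoxymethoxy)-2,2-dimethyl-2H-chromen-8-yl]propan-1-ol
Conditions: LiBH4, MeOH (1.5 equiv), THF, 0 °C; then H2O
Reagents that add atoms: none
Why: Reductive cleavage of the N-acyl oxazolidinone by LiBH4 attacks the more electrophilic exocyclic carbonyl and releases the primary alcohol and the auxiliary under conditions that neither epimerise the stereocentre nor touch the aryl bromide.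

Step 13
Reactants: 24 (2R)-3-[5-bromo-2-methoxy-4-(methoxymethoxy)phenyl]-2-[5-(methoxymethoxy)-2,2-dimethyl-2H-chromen-8-yl]propan-1-ol
Product: 27 (3R)-5-methoxy-7-(methoxymethoxy)-3-[5-(methoxymethoxy)-2,2-dimethyl-2H-chromen-8-yl]-3,4-dihydro-2H-chromene, via aryne lithium alkoxide 25 (not isolated), via C8-lithiated isoflavan 26 (not isolated)
Conditions: LiTMP (lithium 2,2,6,6-tetramethylpiperidide, 3.5 equiv), THF (0.02 M), −78 °C → rt; then H2O
Reagents that add atoms: none
Why: One equivalent of LiTMP makes the lithium alkoxide, a further equivalent removes C8a–H, the only hydrogen ortho to bromine, and the resulting 2-bromoaryllithium loses LiBr to give the C8≡C8a aryne of ring A. The tethered alkoxide then adds to C8a and the C8 aryllithium that results, stabilised by the neighbouring MOM ether, is protonated on quench; the closest known reaction type is the base-induced benzyne cyclisation of 3-(3-halophenyl)propan-1-ols to chromans. Ring C closes in a 6-exo-dig mode, since attack at C8 would need a bridged meta ring and is geometrically excluded. No stereocentre is formed, and C3, which has no acidic hydrogen, should keep its R configuration. The step needs site-selective metalation and regioselective addition: lithiation at C6 between the two ether oxygens is reversible and leads nowhere, whereas lithiation at C8a is drained irreversibly by bromide loss, and the C7 oxygen polarises the aryne so that charge builds on C8 and the nucleophile enters at C8a, the same carbon the tether dictates.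

Step 14
Reactants: 27 (3R)-5-methoxy-7-(methoxymethoxy)-3-[5-(methoxymethoxy)-2,2-dimethyl-2H-chromen-8-yl]-3,4-dihydro-2H-chromene
Product: 28 (3R)-3-(5-hydroxy-2,2-dimethyl-2H-chromen-8-yl)-5-methoxy-3,4-dihydro-2H-chromen-7-ol (CNP0320659.1)
Conditions: HCl (1 M in MeOH), 40 °C
Reagents that add atoms: none
Why: Acid-catalysed transacetalisation to methanol should release both phenols under conditions mild enough for the 2,2-dimethylchromene, and the C3 stereocentre is not acid-labile.

Compound list
1 | 4-hydroxy-2-methoxybenzaldehyde | COc1cc(O)ccc1C=O | starting material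
2 | 5-bromo-4-hydroxy-2-methoxybenzaldehyde | COc1cc(O)c(Br)cc1C=O | intermediate
3 | 5-bromo-2-methoxy-4-(methoxymethoxy)benzaldehyde | COCOc1cc(OC)c(C=O)cc1Br | intermediate
4 | [5-bromo-2-methoxy-4-(methoxymethoxy)phenyl]methanol | COCOc1cc(OC)c(CO)cc1Br | intermediate
5 | 1-bromo-5-(bromomethyl)-4-methoxy-2-(methoxymethoxy)benzene | COCOc1cc(OC)c(CBr)cc1Br | intermediate
6 | 2,4-dihydroxybenzaldehyde | O=Cc1ccc(O)cc1O | starting material
7 | 2-hydroxy-4-(methoxymethoxy)benzaldehyde | COCOc1ccc(C=O)c(O)c1 | intermediate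
8 | 3-chloro-3-methylbut-1-yne | C#CC(C)(C)Cl | starting material
9 | 4-(methoxymethoxy)-2-[(2-methylbut-3-yn-2-yl)oxy]benzaldehyde | COCOc1ccc(C=O)c(OC(C)(C)C#C)c1 | intermediate
10 | 2-hydroxy-4-(methoxymethoxy)-3-(3-methylbuta-1,2-dien-1-yl)benzaldehyde (allenyl phenol) | COCOc1ccc(C=O)c(O)c1C=C=C(C)C | intermediate (not isolated)
11 | 4-(methoxymethoxy)-5-(3-methylbut-2-en-1-ylidene)-6-oxocyclohexa-1,3-diene-1-carbaldehyde (ortho-quinone methide, alkene geometry not specified) | O=CC1=CC=C(OCOC)C(=CC=C(C)C)C1=O | intermediate (not isolated)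
12 | 5-(methoxymethoxy)-2,2-dimethyl-2H-chromene-8-carbaldehyde | O=Cc1ccc(OCOC)c2C=CC(C)(C)Oc12 | intermediate
13 | 5-[5-(methoxymethoxy)-2,2-dimethyl-2H-chromen-8-yl]-4-(4-methylbenzenesulfonyl)-4,5-dihydro-1,3-oxazole (racemic) | Cc1ccc(cc1)S(=O)(=O)C1N=COC1c1ccc(OCOC)c2C=CC(C)(C)Oc12 | intermediate (not isolated)
14 | N-{2-[5-(methoxymethoxy)-2,2-dimethyl-2H-chromen-8-yl]-1-(4-methylbenzenesulfonyl)ethenyl}formamide (present as its potassium salt, alkene geometry not specified) | O=CNC(=Cc1ccc(OCOC)c2C=CC(C)(C)Oc12)S(=O)(=O)c1ccc(C)cc1 | intermediate (not isolated)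
15 | 2-[5-(methoxymethoxy)-2,2-dimethyl-2H-chromen-8-yl]acetonitrile | N#CCc1ccc(OCOC)c2C=CC(C)(C)Oc12 | intermediate
16 | 2-[5-(methoxymethoxy)-2,2-dimethyl-2H-chromen-8-yl]acetamide | NC(=O)Cc1ccc(OCOC)c2C=CC(C)(C)Oc12 | intermediate (not isolated)
17 | potassium 2-[5-(methoxymethoxy)-2,2-dimethyl-2H-chromen-8-yl]acetate | [K+].[O-]C(=O)Cc1ccc(OCOC)c2C=CC(C)(C)Oc12 | intermediate (not isolated)
18 | 2-[5-(methoxymethoxy)-2,2-dimethyl-2H-chromen-8-yl]acetic acid | OC(=O)Cc1ccc(OCOC)c2C=CC(C)(C)Oc12 | intermediate
19 | (4R)-4-benzyl-1,3-oxazolidin-2-one | O=C1N[C@H](Cc2ccccc2)CO1 | starting material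
20 | 2-[5-(methoxymethoxy)-2,2-dimethyl-2H-chromen-8-yl]acetic 2,2-dimethylpropanoic anhydride | CC(C)(C)C(=O)OC(=O)Cc1ccc(OCOC)c2C=CC(C)(C)Oc12 | intermediate (not isolated)
21 | (4R)-4-benzyl-3-{2-[5-(methoxymethoxy)-2,2-dimethyl-2H-chromen-8-yl]acetyl}-1,3-oxazolidin-2-one | O=C1OC[C@@H](Cc2ccccc2)N1C(=O)Cc1ccc(OCOC)c2C=CC(C)(C)Oc12 | intermediate
22 | sodium (Z)-enolate of 21 | [Na+].[O-]/C(=C\c1ccc(OCOC)c2C=CC(C)(C)Oc12)N1C(=O)OC[C@H]1Cc1ccccc1 | intermediate (not isolated)
23 | (4R)-4-benzyl-3-{(2R)-3-[5-bromo-2-methoxy-4-(methoxymethoxy)phenyl]-2-[5-(methoxymethoxy)-2,2-dimethyl-2H-chromen-8-yl]propanoyl}-1,3-oxazolidin-2-one | O=C1OC[C@@H](Cc2ccccc2)N1C(=O)[C@H](Cc1cc(Br)c(OCOC)cc1OC)c1ccc(OCOC)c2C=CC(C)(C)Oc12 | intermediate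
24 | (2R)-3-[5-bromo-2-methoxy-4-(methoxymethoxy)phenyl]-2-[5-(methoxymethoxy)-2,2-dimethyl-2H-chromen-8-yl]propan-1-ol | COc1cc(OCOC)c(Br)cc1C[C@H](c1ccc(OCOC)c2c1OC(C)(C)C=C2)CO | intermediate
25 | lithium alkoxide of the C8≡C8a aryne derived from 24 | COC1=C(C[C@H](c2ccc(OCOC)c3c2OC(C)(C)C=C3)C[O-])C#CC(OCOC)=C1.[Li+] | intermediate (not isolated)
26 | 8-lithio derivative of 27 | COc1cc(OCOC)c([Li])c2c1C[C@H](c1ccc(OCOC)c3c1OC(C)(C)C=C3)CO2 | intermediate (not isolated)
27 | (3R)-5-methoxy-7-(methoxymethoxy)-3-[5-(methoxymethoxy)-2,2-dimethyl-2H-chromen-8-yl]-3,4-dihydro-2H-chromene | COc1cc(OCOC)cc2c1C[C@H](c1ccc(OCOC)c3c1OC(C)(C)C=C3)CO2 | intermediate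
28 | (3R)-3-(5-hydroxy-2,2-dimethyl-2H-chromen-8-yl)-5-methoxy-3,4-dihydro-2H-chromen-7-ol (CNP0320659.1) | COc1cc(O)cc2c1C[C@H](c1ccc(O)c3c1OC(C)(C)C=C3)CO2 | target

Total step count: 14.
Longest linear sequence: 10 steps (steps 5 to 14, from 6 through 7, 9, 12, 15, 18, 21, 23, 24 and 27 to 28); the ring A branch (steps 1 to 4) joins at step 11.

Steps most likely to fail

Step 13. The amide base may rest at C6 between the two ether oxygens or add to the aryne itself, and addition of the lithium alkoxide may be too slow to outrun intermolecular capture of the aryne, so that ring closure stays incomplete. The fallback closes ring C at O1–C2 by a Mitsunobu etherification instead; it sets out from imide 21 and comes back at 27. Commercial 2,4-dihydroxy-6-methoxybenzaldehyde F1 would be converted with MOMCl and K2CO3 into 2-hydroxy-6-methoxy-4-(methoxymethoxy)benzaldehyde F2 (the chelated 2-hydroxyl stays free), tosylated (TsCl, Et3N, DMAP) to the aryl tosylate aldehyde F3, reduced with NaBH4 to the benzylic alcohol F4 and brominated (PPh3, CBr4) to the benzylic bromide F5. The sulfonate, unlike a third ether group, should keep this bromide from ionising. Alkylation of enolate 22 with F5 under the conditions of step 11 should give the alkylated imide F6, LiBH4 the primary alcohol F7, and KOH in aqueous MeOH at reflux the free phenol F8. PPh3 and DIAD in THF would then close the pyran to 27.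

Step 6. O-Alkylation of a phenol locked in a hydrogen bond to the formyl group may stall while the tertiary chloride is lost by elimination. The fallback removes that hydrogen bond by carrying the carbonyl at the alcohol oxidation level through the ether formation and rearrangement; it sets out from 7 and comes back at 12. NaBH4 in MeOH would reduce 7 to 2-(hydroxymethyl)-5-(methoxymethoxy)phenol F9, whose unchelated phenol is alkylated with 8 (DBU, CuCl2·2H2O cat., MeCN; the aliphatic hydroxyl is not deprotonated) to the propargyl ether F10. Heating as in step 7 should give the chromenylmethanol F11, and MnO2 in CH2Cl2 would reoxidise the benzylic alcohol to 12.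

Step 8. With an aldehyde the oxazoline can aromatise by loss of sulfinate or take up methanol before it opens, which diverts material from the nitrile. The fallback builds the extra carbon by olefination and anti-Markovnikov hydration; it sets out from 12 and comes back at 18, bypassing 15. Wittig methylenation (Ph3PCH3Br, KOt-Bu, THF) would give 8-ethenyl-5-(methoxymethoxy)-2,2-dimethyl-2H-chromene F12. 9-BBN should add only to the terminal alkene, since the ring alkene is internal and flanked by a quaternary carbon, and NaOH/H2O2 would give 2-[5-(methoxymethoxy)-2,2-dimethyl-2H-chromen-8-yl]ethan-1-ol F13. TEMPO and PhI(OAc)2 in aqueous MeCN would oxidise F13 to acid 18.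

Further compounds
F1 | step 13 | 2,4-dihydroxy-6-methoxybenzaldehyde (commercial) | COc1cc(O)cc(O)c1C=O
F2 | step 13 | 2-hydroxy-6-methoxy-4-(methoxymethoxy)benzaldehyde | COCOc1cc(O)c(C=O)c(OC)c1
F3 | step 13 | 2-formyl-3-methoxy-5-(methoxymethoxy)phenyl 4-methylbenzenesulfonate | COCOc1cc(OC)c(C=O)c(OS(=O)(=O)c2ccc(C)cc2)c1
F4 | step 13 | 2-(hydroxymethyl)-3-methoxy-5-(methoxymethoxy)phenyl 4-methylbenzenesulfonate | COCOc1cc(OC)c(CO)c(OS(=O)(=O)c2ccc(C)cc2)c1
F5 | step 13 | 2-(bromomethyl)-3-methoxy-5-(methoxymethoxy)phenyl 4-methylbenzenesulfonate | COCOc1cc(OC)c(CBr)c(OS(=O)(=O)c2ccc(C)cc2)c1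
F6 | step 13 | 2-{(2R)-3-[(4R)-4-benzyl-2-oxo-1,3-oxazolidin-3-yl]-2-[5-(methoxymethoxy)-2,2-dimethyl-2H-chromen-8-yl]-3-oxopropyl}-3-methoxy-5-(methoxymethoxy)phenyl 4-methylbenzenesulfonate | O=C1OC[C@@H](Cc2ccccc2)N1C(=O)[C@H](Cc1c(OC)cc(OCOC)cc1OS(=O)(=O)c1ccc(C)cc1)c1ccc(OCOC)c2C=CC(C)(C)Oc12
F7 | step 13 | 2-{(2R)-3-hydroxy-2-[5-(methoxymethoxy)-2,2-dimethyl-2H-chromen-8-yl]propyl}-3-methoxy-5-(methoxymethoxy)phenyl 4-methylbenzenesulfonate | COc1cc(OCOC)cc(OS(=O)(=O)c2ccc(C)cc2)c1C[C@H](c1ccc(OCOC)c2c1OC(C)(C)C=C2)CO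
F8 | step 13 | 2-{(2R)-3-hydroxy-2-[5-(methoxymethoxy)-2,2-dimethyl-2H-chromen-8-yl]propyl}-3-methoxy-5-(methoxymethoxy)phenol | COc1cc(OCOC)cc(O)c1C[C@H](c1ccc(OCOC)c2c1OC(C)(C)C=C2)CO
F9 | step 6 | 2-(hydroxymethyl)-5-(methoxymethoxy)phenol | COCOc1ccc(CO)c(O)c1
F10 | step 6 | {4-(methoxymethoxy)-2-[(2-methylbut-3-yn-2-yl)oxy]phenyl}methanol | COCOc1ccc(CO)c(OC(C)(C)C#C)c1
F11 | step 6 | [5-(methoxymethoxy)-2,2-dimethyl-2H-chromen-8-yl]methanol | OCc1ccc(OCOC)c2C=CC(C)(C)Oc12
F12 | step 8 | 8-ethenyl-5-(methoxymethoxy)-2,2-dimethyl-2H-chromene | C=Cc1ccc(OCOC)c2C=CC(C)(C)Oc12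
F13 | step 8 | 2-[5-(methoxymethoxy)-2,2-dimethyl-2H-chromen-8-yl]ethan-1-ol | OCCc1ccc(OCOC)c2C=CC(C)(C)Oc12
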